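**Retrosynthetic overview**

- The strategy rests on one feature of the 2,3-dihydrobenzofuran: O1 (on C7a) and the isovaleryloxy-bearing C3 (on C3a) sit on adjacent benzene carbons, and the chain O1–C2–C3(OCOR) is the skeleton of an epoxidised enol isovalerate.
- Key disconnection: O1–C7a and C3–C3a are cut together, giving benzyne and a chiral trans enol-ester epoxide whose other carbon carries a masked isopropenyl group (CMe2OTBS). The dihydrofuran is the only ring formed in the route; the benzene ring comes from the aryne precursor.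
- The epoxide comes from an (E)-enol isovalerate by Shi epoxidation. The enol ester is built with fixed geometry from 2-methylbut-3-yn-2-ol by hydroboration and copper-mediated O-alkenylation of isovaleric acid.
- After the annulation: bromination at C5 (para to O1), Stille acetylation, desilylation and dehydration to the isopropenyl group, Noyori reduction and acetylation, then allylic oxidation to the enal.

Key step: step 6

Assumption: the D-fructose-derived ketone is taken to attack the enol ester on the same olefin face as other trans-disubstituted alkenes (the face that gives (R,R)-trans-β-methylstyrene oxide); that face corresponds to the (2R,3R)-epoxide. If the opposite sense were found, the enantiomeric ketone would be used.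

**Route**

Step 1
Reactants: 1 2-methylbut-3-yn-2-ol
Product: 2 tert-butyldimethyl[(2-methylbut-3-yn-2-yl)oxy]silane
Conditions: TBSOTf, 2,6-lutidine, CH2Cl2, 0 °C to rt
Reagents that add atoms: tert-butyldimethylsilyl trifluoromethanesulfonate, CC(C)(C)[Si](C)(C)OS(=O)(=O)C(F)(F)F
Why: Silyl triflate with lutidine is the standard O-silylation for hindered tertiary alcohols, and the terminal alkyne is inert to it.

Step 2
Reactants: 2 tert-butyldimethyl[(2-methylbut-3-yn-2-yl)oxy]silane
Product: 3 tert-butyldimethyl{[(3E)-2-methyl-4-(4,4,5,5-tetramethyl-1,3,2-dioxaborolan-2-yl)but-3-en-2-yl]oxy}silane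
Conditions: pinacolborane, Cp2Zr(H)Cl (5 mol %), Et3N (10 mol %), neat, 60 °C
Reagents that add atoms: pinacolborane, CC1(C)OBOC1(C)C
Why: Zirconocene-hydride-catalysed hydroboration of a terminal alkyne is a syn addition that puts boron on the terminal carbon, which fixes the E geometry of the later enol ester.

Step 3
Reactants: 3 the (E)-alkenyl pinacol boronate
Product: 4 potassium [(1E)-3-(tert-butyldimethylsilyloxy)-3-methylbut-1-en-1-yl]trifluoroborate
Conditions: KHF2 (aq.), MeOH, rt
Reagents that add atoms: potassium hydrogen difluoride, F.[F-].[K+]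
Why: Bifluoride exchange of a pinacol boronate to the trifluoroborate salt is a routine ligand exchange at boron that leaves the alkene geometry and the tertiary silyl ether untouched.

Step 4
Reactants: 4 the potassium (E)-alkenyltrifluoroborate; 5 3-methylbutanoic acid (isovaleric acid)
Product: 6 (1E)-3-(tert-butyldimethylsilyloxy)-3-methylbut-1-en-1-yl 3-methylbutanoate
Conditions: CuBr (cat.), DMAP, 4 Å MS, O2 (1 atm), MeCN, 60 °C
Reagents that add atoms: none
Why: Copper-mediated oxidative C–O coupling of an alkenyltrifluoroborate with a carboxylic acid (Chan–Lam type) transfers the alkenyl group with retention, so the E-enol ester should form without the E/Z mixtures and the β-elimination of silanol that enolising the corresponding β-silyloxy aldehyde would risk.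

Step 5
Reactants: 6 the (E)-enol isovalerate
Product: 7 (2R,3R)-3-[2-(tert-butyldimethylsilyloxy)propan-2-yl]oxiran-2-yl 3-methylbutanoate (trans)
Conditions: D-fructose-derived Shi ketone (1,2:4,5-di-O-isopropylidene-β-D-erythro-hexo-2,3-diulo-2,6-pyranose, 0.3 equiv), Oxone (2KHSO5·KHSO4·K2SO4), K2CO3, Bu4NHSO4, MeCN/CH2(OMe)2–aq. Na2B4O7/Na2EDTA buffer (pH 10.5), −10 to 0 °C; cold non-acidic work-up, used at once
Reagents that add atoms: potassium peroxymonosulfate (active component of Oxone), [K+].[O-]S(=O)(=O)OO
Why: Shi epoxidation (chiral dioxirane made in situ) is a concerted syn oxygen transfer known for enol esters and best for trans-disubstituted alkenes; the spiro transition state should deliver oxygen to the face that makes the silyloxyalkyl-bearing carbon R, the only centre of 7 that is carried into the target.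

Step 6
Reactants: 7 the (2R,3R)-enol-ester epoxide; 8 2-(trimethylsilyl)phenyl trifluoromethanesulfonate
Product: 11 (2S,3S)-2-[2-(tert-butyldimethylsilyloxy)propan-2-yl]-2,3-dihydro-1-benzofuran-3-yl 3-methylbutanoate (2,3-trans), via benzyne 9 (not isolated), via aryl anion–oxiranium zwitterion 10 (not isolated)
Conditions: CsF (3 equiv), MeCN, rt, 8 added slowly
Reagents that add atoms: none
Why: Proposed new method: fluoride removes the silyl group of 8 to release benzyne 9, the epoxide oxygen of 7 adds to its strained triple bond to give zwitterion 10, the O–C bond to the acyloxy carbon then ionises, and the ortho aryl anion bonds to that carbon to form C3–C3a, O1–C7a having formed in the first event. The closest known reaction type is the fluoride-triggered insertion of arynes into the benzylic C–O bond of styrene oxide, which gives 3-aryl-2,3-dihydrobenzofurans; an enol-ester epoxide has not been used in this role. The dihydrofuran ring closes by recombination of the aryl anion with the acyloxy-stabilised cation (formally a 5-exo-trig closure onto the acyloxycarbenium ion), not by backside displacement, which a five-membered transition state cannot reach. C2 keeps the configuration of its epoxide carbon because its C–O bond is never broken, and the new centre C3 is set when the aryl anion meets the planar cation on the face away from the bulky C2 substituent, which should give the 2,3-trans ester. The step needs the acyloxy-side C–O bond to break and not the other one, which the ester oxygen secures by stabilising that cation while the other carbon is neopentyl-like and next to the electron-withdrawing silyloxy carbon; it also needs ring closure to outrun acyl transfer to the aryl anion and its protonation, for which the intimate ion pair in an aprotic medium and the low standing concentration of benzyne are relied on. Benzyne is symmetrical, so no regiochemical question arises at the arene.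

Step 7
Reactants: 11 the (2S,3S)-dihydrobenzofuranyl isovalerate
Product: 12 (2S,3S)-5-bromo-2-[2-(tert-butyldimethylsilyloxy)propan-2-yl]-2,3-dihydro-1-benzofuran-3-yl 3-methylbutanoate
Conditions: NBS, MeCN, 0 °C to rt, dark
Reagents that add atoms: N-bromosuccinimide, O=C1CCC(=O)N1Br
Why: Electrophilic aromatic bromination of an alkyl aryl ether with NBS in a polar solvent goes para to the ring oxygen, here C5, and ionic conditions in the dark avoid benzylic radical bromination at C3.

Step 8
Reactants: 12 the C5 bromide
Product: 14 (2S,3S)-5-acetyl-2-[2-(tert-butyldimethylsilyloxy)propan-2-yl]-2,3-dihydro-1-benzofuran-3-yl 3-methylbutanoate, via 5-(1-ethoxyethenyl) enol ether 13 (not isolated)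
Conditions: tributyl(1-ethoxyvinyl)stannane, Pd(PPh3)4 (5 mol %), toluene, 100 °C; then 1 M HCl, THF, 0 °C
Reagents that add atoms: tributyl(1-ethoxyvinyl)stannane, CCCC[Sn](CCCC)(CCCC)C(=C)OCC; water, O
Why: Stille coupling (oxidative addition of the aryl bromide to zerovalent palladium, transmetalation, reductive elimination) installs a masked acetyl group under neutral conditions that the esters tolerate, and brief dilute acid hydrolyses the enol ether to the methyl ketone.

Step 9
Reactants: 14 the C5 acetyl silyl ether
Product: 15 (2S,3S)-5-acetyl-2-(2-hydroxypropan-2-yl)-2,3-dihydro-1-benzofuran-3-yl 3-methylbutanoate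
Conditions: HF (48 % aq.), MeCN, 0 °C to rt
Reagents that add atoms: none
Why: Acidic fluoride desilylation cleaves the hindered tertiary silyl ether without a basic medium that could eliminate isovaleric acid to the benzofuran, and the C5 acetyl group tempers donation from O1 so the C3 ester should not ionise.

Step 10
Reactants: 15 the tertiary alcohol
Product: 16 (2R,3S)-5-acetyl-2-(prop-1-en-2-yl)-2,3-dihydro-1-benzofuran-3-yl 3-methylbutanoate (same spatial arrangement as 15; the C2 descriptor changes only because the substituent priorities change)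
Conditions: Burgess reagent (methyl N-(triethylammoniosulfonyl)carbamate), toluene, 50 °C
Reagents that add atoms: none
Why: Burgess dehydration is a syn elimination of the sulfamate ester that should take a hydrogen from one of the two unhindered methyl groups and not the single hindered, oxygen-bearing C2–H, giving the isopropenyl group without touching C2 or C3.

Step 11
Reactants: 16 the isopropenyl ketone
Product: 17 (2R,3S)-5-[(1S)-1-hydroxyethyl]-2-(prop-1-en-2-yl)-2,3-dihydro-1-benzofuran-3-yl 3-methylbutanoate
Conditions: RuCl(p-cymene)[(S,S)-TsDPEN] (1 mol %), HCO2H/Et3N (5:2), rt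
Reagents that add atoms: none
Why: Noyori asymmetric transfer hydrogenation delivers hydride to one face of the aryl methyl ketone through the Ru–H/N–H outer-sphere transition state, the (S,S)-ligand giving the (S)-1-arylethanol, and it leaves the isopropenyl group and the ester alone.

Step 12
Reactants: 17 the (S)-benzylic alcohol
Product: 18 (2R,3S)-5-[(1S)-1-acetoxyethyl]-2-(prop-1-en-2-yl)-2,3-dihydro-1-benzofuran-3-yl 3-methylbutanoate
Conditions: Ac2O, pyridine, DMAP (cat.), CH2Cl2, 0 °C
Reagents that add atoms: acetic anhydride, CC(=O)OC(C)=O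
Why: DMAP-catalysed acylation of the secondary alcohol occurs at oxygen with retention at the carbinol carbon.

Step 13
Reactants: 18 the diester with the isopropenyl group
Product: 19 (2R,3S)-5-[(1S)-1-acetoxyethyl]-2-(3-hydroxyprop-1-en-2-yl)-2,3-dihydro-1-benzofuran-3-yl 3-methylbutanoate
Conditions: SeO2 (0.5 equiv), t-BuOOH, CH2Cl2, rt
Reagents that add atoms: selenium dioxide (oxygen carrier), O=[Se]=O; tert-butyl hydroperoxide (terminal oxygen source), CC(C)(C)OO
Why: Riley allylic oxidation (ene reaction with SeO2, then [2,3]-sigmatropic shift) of a 1,1-disubstituted alkene prefers the methyl group over the tertiary C2–H, so the isopropenyl methyl should be hydroxylated; any enal already formed converges in the next step.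

Step 14
Reactants: 19 the allylic alcohol
Product: 20 (2R,3S)-5-[(1S)-1-acetoxyethyl]-2-(3-oxoprop-1-en-2-yl)-2,3-dihydro-1-benzofuran-3-yl 3-methylbutanoate (CNP0252902.2)
Conditions: MnO2 (activated, excess), CH2Cl2, rt
Reagents that add atoms: none
Why: MnO2 oxidises primary allylic alcohols to enals under neutral heterogeneous conditions that should spare both benzylic esters and the base-sensitive C2–H/C3–O array.

**Compound list**

1 | 2-methylbut-3-yn-2-ol | C#CC(C)(C)O | starting material
2 | tert-butyldimethyl[(2-methylbut-3-yn-2-yl)oxy]silane | C#CC(C)(C)O[Si](C)(C)C(C)(C)C | intermediate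
3 | tert-butyldimethyl{[(3E)-2-methyl-4-(4,4,5,5-tetramethyl-1,3,2-dioxaborolan-2-yl)but-3-en-2-yl]oxy}silane | CC(C)(O[Si](C)(C)C(C)(C)C)/C=C/B1OC(C)(C)C(C)(C)O1 | intermediate
4 | potassium [(1E)-3-(tert-butyldimethylsilyloxy)-3-methylbut-1-en-1-yl]trifluoroborate | CC(C)(O[Si](C)(C)C(C)(C)C)/C=C/[B-](F)(F)F.[K+] | intermediate
5 | 3-methylbutanoic acid (isovaleric acid) | CC(C)CC(=O)O | starting material
6 | (1E)-3-(tert-butyldimethylsilyloxy)-3-methylbut-1-en-1-yl 3-methylbutanoate | CC(C)CC(=O)O/C=C/C(C)(C)O[Si](C)(C)C(C)(C)C | intermediate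
7 | (2R,3R)-3-[2-(tert-butyldimethylsilyloxy)propan-2-yl]oxiran-2-yl 3-methylbutanoate (trans) | CC(C)(O[Si](C)(C)C(C)(C)C)[C@H]1O[C@@H]1OC(=O)CC(C)C | intermediate
8 | 2-(trimethylsilyl)phenyl trifluoromethanesulfonate | C[Si](C)(C)c1ccccc1OS(=O)(=O)C(F)(F)F | starting material
9 | benzyne (1,2-didehydrobenzene) | C1#CC=CC=C1 | intermediate
10 | aryl anion–oxiranium zwitterion (epoxide oxygen of 7 bonded to C1 of a phenyl ring whose C2 carries the negative charge; both epoxide carbons configured as in 7) | CC(C)(O[Si](C)(C)C(C)(C)C)[C@H]1[O+](C2=CC=CC=[C-]2)[C@@H]1OC(=O)CC(C)C | intermediate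
11 | (2S,3S)-2-[2-(tert-butyldimethylsilyloxy)propan-2-yl]-2,3-dihydro-1-benzofuran-3-yl 3-methylbutanoate (trans) | CC(C)(O[Si](C)(C)C(C)(C)C)[C@H]1Oc2ccccc2[C@@H]1OC(=O)CC(C)C | intermediate
12 | (2S,3S)-5-bromo-2-[2-(tert-butyldimethylsilyloxy)propan-2-yl]-2,3-dihydro-1-benzofuran-3-yl 3-methylbutanoate | CC(C)(O[Si](C)(C)C(C)(C)C)[C@H]1Oc2ccc(Br)cc2[C@@H]1OC(=O)CC(C)C | intermediate
13 | (2S,3S)-2-[2-(tert-butyldimethylsilyloxy)propan-2-yl]-5-(1-ethoxyethenyl)-2,3-dihydro-1-benzofuran-3-yl 3-methylbutanoate | CC(C)(O[Si](C)(C)C(C)(C)C)[C@H]1Oc2ccc(C(=C)OCC)cc2[C@@H]1OC(=O)CC(C)C | intermediate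
14 | (2S,3S)-5-acetyl-2-[2-(tert-butyldimethylsilyloxy)propan-2-yl]-2,3-dihydro-1-benzofuran-3-yl 3-methylbutanoate | CC(C)(O[Si](C)(C)C(C)(C)C)[C@H]1Oc2ccc(C(C)=O)cc2[C@@H]1OC(=O)CC(C)C | intermediate
15 | (2S,3S)-5-acetyl-2-(2-hydroxypropan-2-yl)-2,3-dihydro-1-benzofuran-3-yl 3-methylbutanoate | CC(C)(O)[C@H]1Oc2ccc(C(C)=O)cc2[C@@H]1OC(=O)CC(C)C | intermediate
16 | (2R,3S)-5-acetyl-2-(prop-1-en-2-yl)-2,3-dihydro-1-benzofuran-3-yl 3-methylbutanoate | C=C(C)[C@H]1Oc2ccc(C(C)=O)cc2[C@@H]1OC(=O)CC(C)C | intermediate
17 | (2R,3S)-5-[(1S)-1-hydroxyethyl]-2-(prop-1-en-2-yl)-2,3-dihydro-1-benzofuran-3-yl 3-methylbutanoate | C=C(C)[C@H]1Oc2ccc([C@H](C)O)cc2[C@@H]1OC(=O)CC(C)C | intermediate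
18 | (2R,3S)-5-[(1S)-1-acetoxyethyl]-2-(prop-1-en-2-yl)-2,3-dihydro-1-benzofuran-3-yl 3-methylbutanoate | C=C(C)[C@H]1Oc2ccc([C@H](C)OC(C)=O)cc2[C@@H]1OC(=O)CC(C)C | intermediate
19 | (2R,3S)-5-[(1S)-1-acetoxyethyl]-2-(3-hydroxyprop-1-en-2-yl)-2,3-dihydro-1-benzofuran-3-yl 3-methylbutanoate | C=C(CO)[C@H]1Oc2ccc([C@H](C)OC(C)=O)cc2[C@@H]1OC(=O)CC(C)C | intermediate
20 | (2R,3S)-5-[(1S)-1-acetoxyethyl]-2-(3-oxoprop-1-en-2-yl)-2,3-dihydro-1-benzofuran-3-yl 3-methylbutanoate | C=C(C=O)[C@H]1Oc2ccc([C@H](C)OC(C)=O)cc2[C@@H]1OC(=O)CC(C)C | target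

**Step count**

Total steps: 14. Longest linear sequence: 14 steps (1 to 20); 5 and 8 enter as purchased materials.

**Steps most likely to fail**

Step 6 (aryne annulation).
- What may go wrong: the aryl anion of the zwitterion may be protonated by the medium or may transfer onto the ester carbonyl before the five-membered ring closes. The epoxide may also rearrange by acyl shift before it meets benzyne, and closure on the planar cation may give poor facial selectivity.
- Fallback (known chemistry, no aryne): it sets out from boronate 3 and comes back at 11. Suzuki–Miyaura coupling of 3 with 1-bromo-2-iodobenzene at the iodide (Pd(PPh3)4, K3PO4, dioxane/H2O, 70 °C) should give 1-bromo-2-[(1E)-3-(tert-butyldimethylsilyloxy)-3-methylbut-1-en-1-yl]benzene F1. Shi epoxidation of this trans-styrene with the same D-fructose-derived ketone should give tert-butyl({2-[(2S,3R)-3-(2-bromophenyl)oxiran-2-yl]propan-2-yl}oxy)dimethylsilane F2. Opening at the benzylic carbon with isovaleric acid 5 and its cesium salt (Cs2CO3, DMF, 80 °C) with inversion should give (1S,2S)-1-(2-bromophenyl)-2-hydroxy-3-methyl-3-(tert-butyldimethylsilyloxy)butyl 3-methylbutanoate F3; the other epoxide carbon is blocked by the adjacent quaternary centre. Intramolecular Ullmann-type C–O coupling of the secondary alcohol with the aryl bromide (CuI, 3,4,7,8-tetramethyl-1,10-phenanthroline, Cs2CO3, toluene, 110 °C) then forms O1–C7a and gives 11. The anti opening of the trans epoxide supplies the 2,3-trans relationship.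

Step 5 (Shi epoxidation of the enol ester).
- What may go wrong: hydrolysis or acyl-shift rearrangement of the enol-ester epoxide in the aqueous basic medium, or insufficient facial selectivity on this hindered alkene.
- Fallback (racemic synthesis and resolution): it sets out from 6 and comes back at 11. Epoxidation with anhydrous dimethyldioxirane in acetone at 0 °C (neutral, non-aqueous) should give the racemic trans-3-[2-(tert-butyldimethylsilyloxy)propan-2-yl]oxiran-2-yl 3-methylbutanoate F4. The annulation of step 6 should then give the racemic trans-2-[2-(tert-butyldimethylsilyloxy)propan-2-yl]-2,3-dihydro-1-benzofuran-3-yl 3-methylbutanoate F5. Preparative HPLC on a chiral stationary phase would separate 11 from (2R,3R)-2-[2-(tert-butyldimethylsilyloxy)propan-2-yl]-2,3-dihydro-1-benzofuran-3-yl 3-methylbutanoate F6.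

Step 13 (allylic oxidation).
- What may go wrong: over-oxidation, attack at the allylic C2–H, or acid-promoted loss of the benzylic esters caused by selenous acid.
- Fallback (ene reaction in place of selenium chemistry): it sets out from 18 and comes back at target 20. The Schenck ene reaction with singlet oxygen (O2, tetraphenylporphyrin, hν, CH2Cl2, 0 °C) should move the double bond into the methyl group and give (2R,3S)-5-[(1S)-1-acetoxyethyl]-2-(3-hydroperoxyprop-1-en-2-yl)-2,3-dihydro-1-benzofuran-3-yl 3-methylbutanoate F7. Ac2O/pyridine/DMAP at 0 °C would then dehydrate the primary allylic hydroperoxide (Kornblum–DeLaMare type) directly to enal 20.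

**Further compounds**

F1 | step 6 | 1-bromo-2-[(1E)-3-(tert-butyldimethylsilyloxy)-3-methylbut-1-en-1-yl]benzene | CC(C)(O[Si](C)(C)C(C)(C)C)/C=C/c1ccccc1Br
F2 | step 6 | tert-butyl({2-[(2S,3R)-3-(2-bromophenyl)oxiran-2-yl]propan-2-yl}oxy)dimethylsilane | CC(C)(O[Si](C)(C)C(C)(C)C)[C@H]1O[C@@H]1c1ccccc1Br
F3 | step 6 | (1S,2S)-1-(2-bromophenyl)-2-hydroxy-3-methyl-3-(tert-butyldimethylsilyloxy)butyl 3-methylbutanoate | CC(C)(O[Si](C)(C)C(C)(C)C)[C@@H](O)[C@@H](OC(=O)CC(C)C)c1ccccc1Br
F4 | step 5 | racemic trans-3-[2-(tert-butyldimethylsilyloxy)propan-2-yl]oxiran-2-yl 3-methylbutanoate (both enantiomers, 1:1) | CC(C)(O[Si](C)(C)C(C)(C)C)[C@H]1O[C@@H]1OC(=O)CC(C)C.CC(C)(O[Si](C)(C)C(C)(C)C)[C@@H]1O[C@H]1OC(=O)CC(C)C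
F5 | step 5 | racemic trans-2-[2-(tert-butyldimethylsilyloxy)propan-2-yl]-2,3-dihydro-1-benzofuran-3-yl 3-methylbutanoate (both enantiomers, 1:1) | CC(C)(O[Si](C)(C)C(C)(C)C)[C@H]1Oc2ccccc2[C@@H]1OC(=O)CC(C)C.CC(C)(O[Si](C)(C)C(C)(C)C)[C@@H]1Oc2ccccc2[C@H]1OC(=O)CC(C)C
F6 | step 5 | (2R,3R)-2-[2-(tert-butyldimethylsilyloxy)propan-2-yl]-2,3-dihydro-1-benzofuran-3-yl 3-methylbutanoate | CC(C)(O[Si](C)(C)C(C)(C)C)[C@@H]1Oc2ccccc2[C@H]1OC(=O)CC(C)C
F7 | step 13 | (2R,3S)-5-[(1S)-1-acetoxyethyl]-2-(3-hydroperoxyprop-1-en-2-yl)-2,3-dihydro-1-benzofuran-3-yl 3-methylbutanoate | C=C(COO)[C@H]1Oc2ccc([C@H](C)OC(C)=O)cc2[C@@H]1OC(=O)CC(C)C
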